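All runs are calculated on assumed constants; the scatter is artificial.

A small charge of catalyst was what I looked at first: ash got 10 mM and cedar 32 mM, and I wanted to know whether ash, with its longer time, still arrived.

| flask | substrate | catalyst | remark | time |
|---|---|---|---|---|
| blue | 0.26 M | 32 mM | run made earlier |  |
| amber | 0.21 M | 15 mM | run made earlier |  |
| ash | 0.15 M | 10 mM |  | 6.0 h |
| cedar | 0.21 M | 32 mM |  | 3.0 h |

- blue (time / min: target / %, substrate / %): 25.0: 43, 55; 50.0: 58, 47; 80.0: 59, 42; 90.0: 65, 38; 120: 62, 40
- amber (time / min: target / %, substrate / %): 25.0: 28, 74; 50.0: 41, 58; 80.0: 50, 48; 90.0: 53, 48; 120: 57, 40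

(standard deviation of a reading: 1.5 percentage points)

- the winner by amount of target, in percent of the substrate charged; "neither" if no more than 2 percentage points parts them (ash / cedar / neither)
- how much target is there at the end, in percent of the substrate charged: ash
- how much target is there at the end, in percent of the substrate charged: cedar

- the analysis behind the earlier runs scatters by 1.5 percentage points, standard deviation

Target and substrate together made 102% of the charge in blue's last reading and 97.0% in amber's, so I followed one conversion. Blue had flattened, and the mean of its late readings gave a plateau P of 62.0%, while amber was still climbing, and I took the same P for amber. I took logarithms of the gap between P and the target. Amber stood at 41% after 50.0 min, which made t_d 106 min at 15 mM: the decade time, the time in which the gap shrinks by a factor of 10. I treated the approach as pseudo-first-order, with t_d inverse to catalyst. That predicted 49.8 min at 32 mM, and blue's reading at 25.0 min, in a flask that also held more substrate than amber, gave 48.7 min, though each reading scatters by 1.5 percentage points. Ash's substrate lay outside what the runs covered, so I watched that assumption.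

The ladder, fastest first, began with cedar's decade of 49.8 min, then ash's of 160 min, then cedar's 3.0 h and ash's 6.0 h. By this reckoning cedar ended 3.61 decades in, and ash 2.26. Ash's reckoned gap of 0.34 points was smaller than the margin of 2 points. I reckoned 61.7% for ash and 62.0% for cedar, hence neither.

The forecast also said neither, with lower figures: 60.7% for ash (57% to 64%) and 61% for cedar (58% to 64%), in its words: “The two runs end the same, so neither wins.”

The flasks gave neither, with ash at 59.9% and cedar at 60.3%.

    substrate + catalyst ⇌ catalyst + target (K = 1.53, k = 0.0155 M⁻¹ s⁻¹)
    target → over-reaction product (k = 4.96 × 10⁻⁷ s⁻¹)

A neighbour of ash had 2.50 mM of catalyst and the same 6.0 h. Its decade time scaled to 638 min, longer than the run, so I reckoned 0.564 of a decade and 45.1% of target. That flask held substrate at 54.6% and target at 45.1% after 6.00 h.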